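**Assumption (one line):** The (R,R) configuration at C7 and the ring carbon bearing the pyran is taken as given. It corresponds to (+)-α-bisabolol, the enantiomer of the common (−)-levomenol (S,S), and I assume (+)-α-bisabolol can be bought as a single stereoisomer.

## Retrosynthesis
1. The target is a 2,2-dimethyl-3-bromotetrahydropyran (oxane) joined to a 3-bromo-4-chloro-4-methylcyclohexane, which is the halogenated bisabolane (bisabolol-derived) skeleton.
2. Disconnect the cyclohexane Br/Cl pair by anti, Markovnikov bromochlorination of a 1-methylcyclohexene (bromoether **3**).
3. Disconnect the pyran C–O and C–Br bonds by 6-endo bromoetherification of the tertiary alcohol onto the prenyl-type alkene of (+)-α-bisabolol (**1**).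
4. The cyclohexane ring and both C–C-framework stereocenters (C7 and the ring CH) come from **1**. The only ring formed is the tetrahydropyran, in step 1.

## Route

**Step 1**
Reactants: **1** (+)-(R,R)-α-bisabolol; **2** N-bromosuccinimide (NBS)
Product: **3** (3S,6R)-3-bromo-2,2,6-trimethyl-6-[(1R)-4-methylcyclohex-3-en-1-yl]oxane
Conditions: NBS (1.05 equiv), CH2Cl2, –78 → –20 °C
Reagents that add atoms: NBS, O=C1CCC(=O)N1Br (adds Br)
Why: This is a bromonium-induced 6-endo bromoetherification. The tertiary OH attacks the bromonium at the tertiary carbon C11 (Markovnikov), anti to Br. In the chair transition state the large cyclohexenyl group at C7 is equatorial and the new C10–Br is equatorial, so they end up trans across the ring, which sets C10 as S. C7 and the ring CH are not touched.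

**Step 2**
Reactants: **3**; **2** NBS; **4** tetraethylammonium chloride
Product: **5** deoxycaespitol, (3S,6R)-3-bromo-6-[(1R,3R,4R)-3-bromo-4-chloro-4-methylcyclohexyl]-2,2,6-trimethyloxane
Conditions: NBS (1.1 equiv), Et4NCl (3 equiv), CH2Cl2/MeCN 1:1, –20 °C; then preparative HPLC to separate diastereomers
Reagents that add atoms: NBS, O=C1CCC(=O)N1Br (adds Br); Et4NCl, CC[N+](CC)(CC)CC.[Cl-] (adds Cl)
Why: This is an electrophilic anti-bromochlorination via a bromonium ion. Chloride opens it at the tertiary carbon (Markovnikov), trans to Br, which gives the 3-Br/4-Cl trans relationship and Cl on the tertiary carbon. The secondary alkyl bromide and the ether in **3** survive these conditions.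

The facial selectivity relative to the equatorial side chain is only modest. The favoured diaxial opening gives the double epimer at C3/C4. The target has Br cis to the side chain, with Br and Cl diequatorial, and is the minor diastereomer, so it is isolated by HPLC.

## Compound list
1 | (+)-α-bisabolol, (R,R) | CC(C)=CCC[C@@](C)(O)[C@@H]1CCC(C)=CC1 | starting material
2 | N-bromosuccinimide | O=C1CCC(=O)N1Br | reagent (starting material)
3 | (3S,6R)-3-bromo-2,2,6-trimethyl-6-[(1R)-4-methylcyclohex-3-en-1-yl]oxane | CC1(C)O[C@@](C)([C@@H]2CCC(C)=CC2)CC[C@@H]1Br | intermediate
4 | tetraethylammonium chloride | CC[N+](CC)(CC)CC.[Cl-] | reagent (starting material)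
5 | deoxycaespitol | CC1(C)O[C@@](C)([C@@H]2CC[C@@](C)(Cl)[C@H](Br)C2)CC[C@@H]1Br | target

## Totals
Total steps: 2. Longest linear sequence: 2.

## Three most likely failure points
There are only two steps, so these are failure modes across them.

1. **Step 2, diastereoselectivity.** The target (Br cis to the side chain) is the minor bromochlorination product, because the diaxial opening with an equatorial side chain gives the epimer.
   - Fallback: change the approach and halogenate **3** with a vanadium bromoperoxidase/H2O2/KBr/KCl system (pH ~6), where the enzyme pocket rather than substrate conformation controls the face.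
2. **Step 1, chemoselectivity.** The ring trisubstituted alkene can compete with the prenyl alkene for bromonium formation.
   - Fallback: reorder. Bromochlorinate (R)-limonene first, where only the ring alkene reacts. Then cleave the isopropenyl group selectively to the methyl ketone, add 4-methylpent-3-enylMgBr (separating the C7 epimers), and finish with bromoetherification of the now-unique alkene.
3. **Step 1, C10 diastereoselectivity and ring size.** The chair-transition-state preference is only moderate, so some 10R epimer or 5-exo product may form.
   - Fallback: build the pyran by acid-catalysed hydroalkoxylation of a C7=C8 alkene precursor that already carries the C10 bromide. This shifts C7/C10 control to thermodynamic equilibration.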